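**Plan** (locants: ring C1 carries the side chain, C2 OAc, C3 OAng, C4(CH3)/C5 epoxide, C6 H2; chain C7(=C14H2), C8 OAng, C9, C10/C11 epoxide)
- Cuts, in retrosynthetic order: the two angelates and the 10,11-epoxide; the 4,5-epoxide; C8–C9 (allyl addition to a C8 lactol, prenyl by cross-metathesis); C7=C14 (lactone α-methylenation); the C2–O bond (Baeyer–Villiger insertion into C2–C8); last C2–C3 and C1–C6 (Diels–Alder).
- Feature used: the cis triad C3–O / C2–O / C1–C7 plus the 1,4-dioxygen pattern O–C2–C1–C7–C8–O. C2, C1, C7, C8 are the four carbons of cyclobut-2-enone; C3, C4(CH3), C5, C6 are tiglaldehyde.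
- Forward: the Diels–Alder reaction forms the cyclohexene with a cis-fused cyclobutanone; Baeyer–Villiger oxidation gives the cis-fused γ-lactone C2–O–C8(=O)–C7–C1. The lactone is methylenated at C7, reduced and opened at C8 by allyl addition; the two oxiranes are made late.
- Stereochemistry: C1, C2, C3 from the catalyst-controlled endo cycloaddition (C2 retained in the Baeyer–Villiger step); C4/C5 from the 3-OH-directed vanadium epoxidation; C8 from CBS reduction; C10 from Shi epoxidation.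

Key step: step 4

Remark: cyclobut-2-enone is not assumed to be purchasable and is made in two steps; the target locants above are used in all "Why" lines.

Step 1
Reactants: 1 3-oxocyclobutane-1-carboxylic acid
Product: 2 3-bromocyclobutan-1-one
Conditions: HgO (red), Br2, MgSO4, CH2Cl2, reflux
Reagents that add atoms: bromine, BrBr
Why: Cristol–Firth variant of the Hunsdiecker reaction, in which the acyl hypobromite from the mercury carboxylate fragments by a radical chain to the bromide with loss of CO2; no stereocentre is involved.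

Step 2
Reactants: 2 3-bromocyclobutan-1-one
Product: 3 cyclobut-2-en-1-one
Conditions: n-Bu3N, neat, rt, product distilled at reduced pressure into a −78 °C trap
Reagents that add atoms: none
Why: E1cB dehydrobromination of the β-bromo ketone by a hindered tertiary amine, with the volatile enone removed from the salt as it forms.

Step 3
Reactants: 4 (E)-2-methylbut-2-enal (tiglaldehyde)
Product: 5 tert-butyl(dimethyl){[(1E)-2-methylbuta-1,3-dien-1-yl]oxy}silane
Conditions: TBSOTf, Et3N, Et2O, 0 °C to rt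
Reagents that add atoms: tert-butyldimethylsilyl trifluoromethanesulfonate, CC(C)(C)[Si](C)(C)OS(=O)(=O)C(F)(F)F
Why: O-silylation of the enal and γ-deprotonation (vinylogous silyl enol ether formation) should give the dienol ether mainly as the 1E isomer (oxygen trans to the vinyl group); the minor Z isomer is a spectator in step 4.

Step 4
Reactants: 3 cyclobut-2-en-1-one; 5 tert-butyl(dimethyl){[(1E)-2-methylbuta-1,3-dien-1-yl]oxy}silane
Product: 6 (1S,5R,6R)-5-[(tert-butyldimethylsilyl)oxy]-4-methylbicyclo[4.2.0]oct-3-en-7-one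
Conditions: chiral B-(o-tolyl)oxazaborolidinium triflimide (from the diphenylprolinol-derived oxazaborolidine and Tf2NH, 10–20 mol %), 5 (1.5 equiv), CH2Cl2, −78 °C
Reagents that add atoms: none
Why: Concerted, asynchronous [4+2] cycloaddition of the strained enone 3, activated by coordination of its carbonyl oxygen to the chiral boron Lewis acid, with the electron-rich diene 5; the closest known reactions are the thermal and Lewis-acid-promoted Diels–Alder reactions of cyclobut-2-enone with 1-oxygenated dienes and the oxazaborolidinium-catalysed enantioselective Diels–Alder reactions of cyclic enones. The six-membered ring closes by intermolecular suprafacial addition across the ring-locked cis alkene of 3 (new bonds C2–C3 and C1–C6), so the cyclobutanone is cis-fused and the C2–C8 and C1–C7 bonds are cis. The endo transition state (carbonyl under the diene) places the OTBS group of the E-diene on the face of the C2–C8 bond, which sets C3 cis to C2 and C1. Absolute configuration comes from the catalyst shielding one face of the bound enone; which antipode gives (1S,5R,6R)-6 is to be fixed by correlation on the first run, both antipodes being available. The step needs "ortho" regiochemistry (oxygen-bearing diene terminus to the enone α-carbon), secured by the 1-silyloxy donor, which puts the large HOMO coefficient on the CH2 terminus and should outweigh the opposing 2-methyl group; only the E-diene can reach the reactive s-cis conformation.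

Step 5
Reactants: 6 (1S,5R,6R)-5-[(tert-butyldimethylsilyl)oxy]-4-methylbicyclo[4.2.0]oct-3-en-7-one
Product: 7 (3aS,7S,7aR)-7-[(tert-butyldimethylsilyl)oxy]-6-methyl-3a,4,7,7a-tetrahydro-1-benzofuran-2(3H)-one
Conditions: 30 % aq. H2O2, NaOH (0.3 equiv), THF–MeOH, 0 °C; work-up at pH 4
Reagents that add atoms: hydrogen peroxide, OO
Why: Baeyer–Villiger oxidation of a strained cyclobutanone by hydroperoxide anion, in which the more substituted ring-fusion carbon C2 should migrate with retention (C2–C8 becomes C2–O–C8), while the trisubstituted alkene is inert to this nucleophilic oxidant.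

Step 6
Reactants: 7 (3aS,7S,7aR)-7-[(tert-butyldimethylsilyl)oxy]-6-methyl-3a,4,7,7a-tetrahydro-1-benzofuran-2(3H)-one
Product: 10 (3aS,7S,7aR)-7-[(tert-butyldimethylsilyl)oxy]-6-methyl-3-methylidene-3a,4,7,7a-tetrahydro-1-benzofuran-2(3H)-one, via Mannich base 8 (not isolated), via methiodide 9 (not isolated)
Conditions: LDA, THF, −78 °C; CH2=NMe2+ I−, −78 °C to rt; MeI, MeOH, rt; aq. NaHCO3, CH2Cl2, rt
Reagents that add atoms: N,N-dimethylmethyleneiminium iodide (Eschenmoser's salt), C=[N+](C)C.[I-]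
Why: Mannich reaction of the lactone lithium enolate, N-methylation and β-elimination is the standard α-methylenation of γ-butyrolactones and installs C14; the transient C7 stereocentre is destroyed and C1 is not acidic.

Step 7
Reactants: 10 (3aS,7S,7aR)-7-[(tert-butyldimethylsilyl)oxy]-6-methyl-3-methylidene-3a,4,7,7a-tetrahydro-1-benzofuran-2(3H)-one
Product: 11 (3aS,7S,7aR)-7-[(tert-butyldimethylsilyl)oxy]-6-methyl-3-methylidene-2,3,3a,4,7,7a-hexahydro-1-benzofuran-2-ol (anomers)
Conditions: DIBAL-H (1.1 equiv), CH2Cl2, −78 °C; Rochelle salt work-up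
Reagents that add atoms: none
Why: Partial reduction of the lactone at −78 °C should stop at the aluminium lactolate and give the lactol, a masked C8 aldehyde, 1,2-reduction being the usual course for α-methylene lactones.

Step 8
Reactants: 11 (3aS,7S,7aR)-7-[(tert-butyldimethylsilyl)oxy]-6-methyl-3-methylidene-2,3,3a,4,7,7a-hexahydro-1-benzofuran-2-ol
Product: 12 (1R,2S,6S)-2-[(tert-butyldimethylsilyl)oxy]-6-(3-hydroxyhexa-1,5-dien-2-yl)-3-methylcyclohex-3-en-1-ol (C8 epimers)
Conditions: allylmagnesium bromide (3 equiv), THF, 0 °C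
Reagents that add atoms: allylmagnesium bromide, C=CC[Mg]Br
Why: Grignard 1,2-addition to the open hydroxy-enal tautomer of the lactol (one equivalent deprotonates it) forms C8–C9; the C8 configuration is not controlled here and is erased in step 10.

Step 9
Reactants: 12 (1R,2S,6S)-2-[(tert-butyldimethylsilyl)oxy]-6-(3-hydroxyhexa-1,5-dien-2-yl)-3-methylcyclohex-3-en-1-ol
Product: 13 (1R,2S,6S)-2-[(tert-butyldimethylsilyl)oxy]-6-(3-hydroxy-6-methylhepta-1,5-dien-2-yl)-3-methylcyclohex-3-en-1-ol (C8 epimers)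
Conditions: Grubbs second-generation catalyst (5 mol %), 2-methylbut-2-ene–CH2Cl2, 40 °C
Reagents that add atoms: 2-methylbut-2-ene, CC=C(C)C
Why: Olefin cross-metathesis of the monosubstituted alkene with 2-methylbut-2-ene converts allyl into prenyl, while the 1,1-disubstituted C7=C14 and the trisubstituted ring alkene are too hindered to take part.

Step 10
Reactants: 13 (1R,2S,6S)-2-[(tert-butyldimethylsilyl)oxy]-6-(3-hydroxy-6-methylhepta-1,5-dien-2-yl)-3-methylcyclohex-3-en-1-ol
Product: 14 2-[(1S,5S,6R)-5-[(tert-butyldimethylsilyl)oxy]-6-hydroxy-4-methylcyclohex-3-en-1-yl]-6-methylhepta-1,5-dien-3-one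
Conditions: activated MnO2, CH2Cl2, rt
Reagents that add atoms: none
Why: Chemoselective MnO2 oxidation of the allylic C8 alcohol leaves the saturated, hindered C2–OH untouched, which differentiates the two hydroxyls released from the lactone and converges both C8 epimers.

Step 11
Reactants: 14 2-[(1S,5S,6R)-5-[(tert-butyldimethylsilyl)oxy]-6-hydroxy-4-methylcyclohex-3-en-1-yl]-6-methylhepta-1,5-dien-3-one
Product: 15 (1R,2S,6S)-2-[(tert-butyldimethylsilyl)oxy]-3-methyl-6-(6-methyl-3-oxohepta-1,5-dien-2-yl)cyclohex-3-en-1-yl acetate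
Conditions: Ac2O, pyridine, DMAP (cat.), CH2Cl2, 0 °C
Reagents that add atoms: acetic anhydride, CC(=O)OC(C)=O
Why: DMAP-catalysed acetylation of the only free hydroxyl places the acetate at C2 while O3 is silylated and C8 is a ketone; low temperature and short contact limit base-induced migration of C10=C11 into conjugation.

Step 12
Reactants: 15 (1R,2S,6S)-2-[(tert-butyldimethylsilyl)oxy]-3-methyl-6-(6-methyl-3-oxohepta-1,5-dien-2-yl)cyclohex-3-en-1-yl acetate
Product: 16 (1R,2S,6S)-2-hydroxy-3-methyl-6-(6-methyl-3-oxohepta-1,5-dien-2-yl)cyclohex-3-en-1-yl acetate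
Conditions: HF·pyridine, pyridine–THF, 0 °C to rt
Reagents that add atoms: none
Why: Fluoride cleavage of the secondary TBS ether under buffered, weakly acidic conditions, chosen to avoid alkoxide-mediated acetyl migration from O2 to O3.

Step 13
Reactants: 16 (1R,2S,6S)-2-hydroxy-3-methyl-6-(6-methyl-3-oxohepta-1,5-dien-2-yl)cyclohex-3-en-1-yl acetate
Product: 17 (1R,2R,3R,4S,6S)-2-hydroxy-1-methyl-4-(6-methyl-3-oxohepta-1,5-dien-2-yl)-7-oxabicyclo[4.1.0]heptan-3-yl acetate
Conditions: VO(acac)2 (5 mol %), t-BuOOH (in decane), CH2Cl2, 0 °C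
Reagents that add atoms: tert-butyl hydroperoxide, CC(C)(C)OO
Why: Hydroxyl-directed epoxidation, in which the vanadium alkoxide of the allylic C3–OH delivers oxygen to the same face of C4=C5 and gives the cis epoxy alcohol; the enone and the isolated prenyl alkene have no directing hydroxyl and should react far more slowly.

Step 14
Reactants: 17 (1R,2R,3R,4S,6S)-2-hydroxy-1-methyl-4-(6-methyl-3-oxohepta-1,5-dien-2-yl)-7-oxabicyclo[4.1.0]heptan-3-yl acetate
Product: 18 (1R,2R,3R,4S,6S)-2-hydroxy-4-[(3S)-3-hydroxy-6-methylhepta-1,5-dien-2-yl]-1-methyl-7-oxabicyclo[4.1.0]heptan-3-yl acetate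
Conditions: (R)-2-methyl-CBS-oxazaborolidine (0.5 equiv), catecholborane (2.5 equiv), toluene–CH2Cl2, −78 °C; pH 7 buffer work-up
Reagents that add atoms: none
Why: Corey–Bakshi–Shibata reduction with the 2-substituted vinyl group as the large and the CH2-prenyl group as the small substituent, so the (R)-catalyst should give the 8S allylic alcohol under reagent control; catecholborane at −78 °C should spare the alkenes, the epoxide and the acetate.

Step 15
Reactants: 18 (1R,2R,3R,4S,6S)-2-hydroxy-4-[(3S)-3-hydroxy-6-methylhepta-1,5-dien-2-yl]-1-methyl-7-oxabicyclo[4.1.0]heptan-3-yl acetate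
Product: 19 (1S,2R,3R,4S,6S)-3-acetoxy-1-methyl-4-{(3S)-6-methyl-3-[(Z)-2-methylbut-2-enoyloxy]hepta-1,5-dien-2-yl}-7-oxabicyclo[4.1.0]heptan-2-yl (Z)-2-methylbut-2-enoate
Conditions: angelic acid, 2,4,6-trichlorobenzoyl chloride, Et3N, toluene, rt; then 18, 75 °C (no DMAP)
Reagents that add atoms: angelic acid [(Z)-2-methylbut-2-enoic acid], C/C=C(/C)C(=O)O
Why: Yamaguchi-type esterification through the mixed angelic 2,4,6-trichlorobenzoic anhydride without a nucleophilic catalyst, the conditions under which angelates of hindered secondary alcohols form without Z-to-E isomerisation to tiglates; both hydroxyls (O3 and O8) are acylated in one operation.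

Step 16
Reactants: 19 (1S,2R,3R,4S,6S)-3-acetoxy-1-methyl-4-{(3S)-6-methyl-3-[(Z)-2-methylbut-2-enoyloxy]hepta-1,5-dien-2-yl}-7-oxabicyclo[4.1.0]heptan-2-yl (Z)-2-methylbut-2-enoate
Product: 20 (1S,2R,3R,4S,6S)-3-acetoxy-4-{(3S)-4-[(2S)-3,3-dimethyloxiran-2-yl]-3-[(Z)-2-methylbut-2-enoyloxy]but-1-en-2-yl}-1-methyl-7-oxabicyclo[4.1.0]heptan-2-yl (Z)-2-methylbut-2-enoate (CNP0118696.1)
Conditions: L-fructose-derived Shi ketone (30 mol %), Oxone, K2CO3, n-Bu4NHSO4 (cat.), MeCN–dimethoxymethane–aq. buffer (pH 10.5), 0 °C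
Reagents that add atoms: potassium peroxymonosulfate (Oxone), [K+].[O-]S(=O)(=O)OO
Why: Shi asymmetric epoxidation, in which the chiral dioxirane epoxidises the electron-rich trisubstituted C10=C11 through a spiro transition state with reagent-controlled facial selectivity (the L-fructose-derived ketone for 10S); the conjugated angelate alkenes and the 1,1-disubstituted, ester-flanked C7=C14 are electron-poor or poorly matched to the catalyst.

**Compound list**
1 | 3-oxocyclobutane-1-carboxylic acid | O=C1CC(C(=O)O)C1 | starting material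
2 | 3-bromocyclobutan-1-one | O=C1CC(Br)C1 | intermediate
3 | cyclobut-2-en-1-one | O=C1CC=C1 | intermediate
4 | (E)-2-methylbut-2-enal (tiglaldehyde) | C/C=C(\C)C=O | starting material
5 | tert-butyl(dimethyl){[(1E)-2-methylbuta-1,3-dien-1-yl]oxy}silane | C=C/C(C)=C/O[Si](C)(C)C(C)(C)C | intermediate
6 | (1S,5R,6R)-5-[(tert-butyldimethylsilyl)oxy]-4-methylbicyclo[4.2.0]oct-3-en-7-one (cis-fused, OTBS cis to the C6–C7 bond) | O=C1C[C@@H]2CC=C(C)[C@H](O[Si](C)(C)C(C)(C)C)[C@@H]21 | intermediate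
7 | (3aS,7S,7aR)-7-[(tert-butyldimethylsilyl)oxy]-6-methyl-3a,4,7,7a-tetrahydro-1-benzofuran-2(3H)-one | O=C1C[C@@H]2CC=C(C)[C@H](O[Si](C)(C)C(C)(C)C)[C@@H]2O1 | intermediate
8 | (3R,3aS,7S,7aR)-7-[(tert-butyldimethylsilyl)oxy]-3-[(dimethylamino)methyl]-6-methyl-3a,4,7,7a-tetrahydro-1-benzofuran-2(3H)-one (Mannich base, exo epimer expected, not isolated) | O=C1[C@@H](CN(C)C)[C@@H]2CC=C(C)[C@H](O[Si](C)(C)C(C)(C)C)[C@@H]2O1 | intermediate
9 | N-methyl ammonium iodide (methiodide) of 8 (not isolated) | O=C1[C@@H](C[N+](C)(C)C)[C@@H]2CC=C(C)[C@H](O[Si](C)(C)C(C)(C)C)[C@@H]2O1.[I-] | intermediate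
10 | (3aS,7S,7aR)-7-[(tert-butyldimethylsilyl)oxy]-6-methyl-3-methylidene-3a,4,7,7a-tetrahydro-1-benzofuran-2(3H)-one | O=C1C(=C)[C@@H]2CC=C(C)[C@H](O[Si](C)(C)C(C)(C)C)[C@@H]2O1 | intermediate
11 | (3aS,7S,7aR)-7-[(tert-butyldimethylsilyl)oxy]-6-methyl-3-methylidene-2,3,3a,4,7,7a-hexahydro-1-benzofuran-2-ol (anomeric mixture) | OC1C(=C)[C@@H]2CC=C(C)[C@H](O[Si](C)(C)C(C)(C)C)[C@@H]2O1 | intermediate
12 | (1R,2S,6S)-2-[(tert-butyldimethylsilyl)oxy]-6-(3-hydroxyhexa-1,5-dien-2-yl)-3-methylcyclohex-3-en-1-ol (C8 epimers) | C=CCC(O)C(=C)[C@@H]1CC=C(C)[C@H](O[Si](C)(C)C(C)(C)C)[C@@H]1O | intermediate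
13 | (1R,2S,6S)-2-[(tert-butyldimethylsilyl)oxy]-6-(3-hydroxy-6-methylhepta-1,5-dien-2-yl)-3-methylcyclohex-3-en-1-ol (C8 epimers) | CC(C)=CCC(O)C(=C)[C@@H]1CC=C(C)[C@H](O[Si](C)(C)C(C)(C)C)[C@@H]1O | intermediate
14 | 2-[(1S,5S,6R)-5-[(tert-butyldimethylsilyl)oxy]-6-hydroxy-4-methylcyclohex-3-en-1-yl]-6-methylhepta-1,5-dien-3-one | CC(C)=CCC(=O)C(=C)[C@@H]1CC=C(C)[C@H](O[Si](C)(C)C(C)(C)C)[C@@H]1O | intermediate
15 | (1R,2S,6S)-2-[(tert-butyldimethylsilyl)oxy]-3-methyl-6-(6-methyl-3-oxohepta-1,5-dien-2-yl)cyclohex-3-en-1-yl acetate | CC(C)=CCC(=O)C(=C)[C@@H]1CC=C(C)[C@H](O[Si](C)(C)C(C)(C)C)[C@@H]1OC(C)=O | intermediate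
16 | (1R,2S,6S)-2-hydroxy-3-methyl-6-(6-methyl-3-oxohepta-1,5-dien-2-yl)cyclohex-3-en-1-yl acetate | CC(C)=CCC(=O)C(=C)[C@@H]1CC=C(C)[C@H](O)[C@@H]1OC(C)=O | intermediate
17 | (1R,2R,3R,4S,6S)-2-hydroxy-1-methyl-4-(6-methyl-3-oxohepta-1,5-dien-2-yl)-7-oxabicyclo[4.1.0]heptan-3-yl acetate | CC(C)=CCC(=O)C(=C)[C@@H]1C[C@@H]2O[C@]2(C)[C@H](O)[C@@H]1OC(C)=O | intermediate
18 | (1R,2R,3R,4S,6S)-2-hydroxy-4-[(3S)-3-hydroxy-6-methylhepta-1,5-dien-2-yl]-1-methyl-7-oxabicyclo[4.1.0]heptan-3-yl acetate | CC(C)=CC[C@H](O)C(=C)[C@@H]1C[C@@H]2O[C@]2(C)[C@H](O)[C@@H]1OC(C)=O | intermediate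
19 | (1S,2R,3R,4S,6S)-3-acetoxy-1-methyl-4-{(3S)-6-methyl-3-[(Z)-2-methylbut-2-enoyloxy]hepta-1,5-dien-2-yl}-7-oxabicyclo[4.1.0]heptan-2-yl (Z)-2-methylbut-2-enoate | CC(C)=CC[C@H](OC(=O)/C(C)=C\C)C(=C)[C@@H]1C[C@@H]2O[C@]2(C)[C@H](OC(=O)/C(C)=C\C)[C@@H]1OC(C)=O | intermediate
20 | (1S,2R,3R,4S,6S)-3-acetoxy-4-{(3S)-4-[(2S)-3,3-dimethyloxiran-2-yl]-3-[(Z)-2-methylbut-2-enoyloxy]but-1-en-2-yl}-1-methyl-7-oxabicyclo[4.1.0]heptan-2-yl (Z)-2-methylbut-2-enoate (CNP0118696.1) | C=C([C@H](C[C@@H]1OC1(C)C)OC(=O)/C(C)=C\C)[C@@H]1C[C@@H]2O[C@]2(C)[C@H](OC(=O)/C(C)=C\C)[C@@H]1OC(C)=O | target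

**Step count**
Total: 16 steps. Longest linear sequence: 15 steps (steps 1, 2, 4–16, from 1); the diene branch (step 3) is one step.

**Steps most likely to fail**

Step 4 (key cycloaddition). The acidic catalyst may desilylate or oligomerise the dienol ether, a stepwise Mukaiyama–Michael addition may compete with cycloaddition, and facial discrimination on a dienophile as small as cyclobutenone may be too low. The fallback gives up catalyst control and resolves instead. It sets out from 3 and 5: the uncatalysed (or ZnCl2-promoted) cycloaddition in CH2Cl2 should give racemic adduct, that is 6 together with (1R,5S,6S)-5-[(tert-butyldimethylsilyl)oxy]-4-methylbicyclo[4.2.0]oct-3-en-7-one F1. Alkaline H2O2 as in step 5 converts the pair into 7 and the antipodal lactone (3aR,7R,7aS)-7-[(tert-butyldimethylsilyl)oxy]-6-methyl-3a,4,7,7a-tetrahydro-1-benzofuran-2(3H)-one F2. HF·pyridine removes the silyl group to give (3aS,7S,7aR)-7-hydroxy-6-methyl-3a,4,7,7a-tetrahydro-1-benzofuran-2(3H)-one F3 and its antipode (3aR,7R,7aS)-7-hydroxy-6-methyl-3a,4,7,7a-tetrahydro-1-benzofuran-2(3H)-one F4. A lipase (screened so that the unwanted antipode is acylated) with vinyl acetate converts F4 into (3aR,7R,7aS)-6-methyl-2-oxo-2,3,3a,4,7,7a-hexahydro-1-benzofuran-7-yl acetate F5, which is separated from unreacted F3 by chromatography. TBSCl and imidazole turn F3 back into 7, where the route is rejoined.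

Step 12 (unmasking O3 beside the skipped enone). Once the C3 hydroxyl is free, C10=C11 may migrate into conjugation with the C8 ketone, the C3–OH (1,3-cis to the side chain) may add to the C14=C7–C8=O acceptor, and the acetyl group may migrate from O2 to O3. The fallback removes the enone before O3 is unmasked and installs the angelates one at a time. It sets out from 15: CBS reduction as in step 14 should give (1R,2S,6S)-2-[(tert-butyldimethylsilyl)oxy]-6-[(3S)-3-hydroxy-6-methylhepta-1,5-dien-2-yl]-3-methylcyclohex-3-en-1-yl acetate F6. Mixed-anhydride angeloylation as in step 15 gives (3S)-2-[(1S,5S,6R)-6-acetoxy-5-[(tert-butyldimethylsilyl)oxy]-4-methylcyclohex-3-en-1-yl]-6-methylhepta-1,5-dien-3-yl (Z)-2-methylbut-2-enoate F7. HF·pyridine gives (3S)-2-[(1S,5S,6R)-6-acetoxy-5-hydroxy-4-methylcyclohex-3-en-1-yl]-6-methylhepta-1,5-dien-3-yl (Z)-2-methylbut-2-enoate F8. VO(acac)2/t-BuOOH, now with no other allylic alcohol present, gives (3S)-2-[(1R,2R,3R,4S,6S)-3-acetoxy-2-hydroxy-1-methyl-7-oxabicyclo[4.1.0]heptan-4-yl]-6-methylhepta-1,5-dien-3-yl (Z)-2-methylbut-2-enoate F9. A second angeloylation at O3 rejoins the route at 19.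

Step 15 (double angeloylation). Acylation of the hindered C3–OH (flanked by the epoxide and the acetate) may be slow, so the activated angelate may isomerise to the tiglate and the acetyl group may migrate at the temperature needed. The fallback builds the Z double bonds after the acyl groups are attached. It sets out from 18: esterification with 2-[bis(2,2,2-trifluoroethoxy)phosphoryl]propanoic acid (DIC, cat. DMAP, CH2Cl2) should give the bis(phosphonopropanoate) (1S,2R,3R,4S,6S)-3-acetoxy-1-methyl-4-{(3S)-6-methyl-3-[2-(bis(2,2,2-trifluoroethoxy)phosphoryl)propanoyloxy]hepta-1,5-dien-2-yl}-7-oxabicyclo[4.1.0]heptan-2-yl 2-[bis(2,2,2-trifluoroethoxy)phosphoryl]propanoate F10. Still–Gennari olefination (KHMDS, 18-crown-6, THF, −78 °C, acetaldehyde) should form both Z-2-methylbut-2-enoates and rejoins the route at 19.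

Further compounds
F1 | step 4 | (1R,5S,6S)-5-[(tert-butyldimethylsilyl)oxy]-4-methylbicyclo[4.2.0]oct-3-en-7-one | O=C1C[C@H]2CC=C(C)[C@@H](O[Si](C)(C)C(C)(C)C)[C@H]21
F2 | step 4 | (3aR,7R,7aS)-7-[(tert-butyldimethylsilyl)oxy]-6-methyl-3a,4,7,7a-tetrahydro-1-benzofuran-2(3H)-one | O=C1C[C@H]2CC=C(C)[C@@H](O[Si](C)(C)C(C)(C)C)[C@H]2O1
F3 | step 4 | (3aS,7S,7aR)-7-hydroxy-6-methyl-3a,4,7,7a-tetrahydro-1-benzofuran-2(3H)-one | O=C1C[C@@H]2CC=C(C)[C@H](O)[C@@H]2O1
F4 | step 4 | (3aR,7R,7aS)-7-hydroxy-6-methyl-3a,4,7,7a-tetrahydro-1-benzofuran-2(3H)-one | O=C1C[C@H]2CC=C(C)[C@@H](O)[C@H]2O1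
F5 | step 4 | (3aR,7R,7aS)-6-methyl-2-oxo-2,3,3a,4,7,7a-hexahydro-1-benzofuran-7-yl acetate | O=C1C[C@H]2CC=C(C)[C@@H](OC(C)=O)[C@H]2O1
F6 | step 12 | (1R,2S,6S)-2-[(tert-butyldimethylsilyl)oxy]-6-[(3S)-3-hydroxy-6-methylhepta-1,5-dien-2-yl]-3-methylcyclohex-3-en-1-yl acetate | CC(C)=CC[C@H](O)C(=C)[C@@H]1CC=C(C)[C@H](O[Si](C)(C)C(C)(C)C)[C@@H]1OC(C)=O
F7 | step 12 | (3S)-2-[(1S,5S,6R)-6-acetoxy-5-[(tert-butyldimethylsilyl)oxy]-4-methylcyclohex-3-en-1-yl]-6-methylhepta-1,5-dien-3-yl (Z)-2-methylbut-2-enoate | CC(C)=CC[C@H](OC(=O)/C(C)=C\C)C(=C)[C@@H]1CC=C(C)[C@H](O[Si](C)(C)C(C)(C)C)[C@@H]1OC(C)=O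
F8 | step 12 | (3S)-2-[(1S,5S,6R)-6-acetoxy-5-hydroxy-4-methylcyclohex-3-en-1-yl]-6-methylhepta-1,5-dien-3-yl (Z)-2-methylbut-2-enoate | CC(C)=CC[C@H](OC(=O)/C(C)=C\C)C(=C)[C@@H]1CC=C(C)[C@H](O)[C@@H]1OC(C)=O
F9 | step 12 | (3S)-2-[(1R,2R,3R,4S,6S)-3-acetoxy-2-hydroxy-1-methyl-7-oxabicyclo[4.1.0]heptan-4-yl]-6-methylhepta-1,5-dien-3-yl (Z)-2-methylbut-2-enoate | CC(C)=CC[C@H](OC(=O)/C(C)=C\C)C(=C)[C@@H]1C[C@@H]2O[C@]2(C)[C@H](O)[C@@H]1OC(C)=O
F10 | step 15 | (1S,2R,3R,4S,6S)-3-acetoxy-1-methyl-4-{(3S)-6-methyl-3-[2-(bis(2,2,2-trifluoroethoxy)phosphoryl)propanoyloxy]hepta-1,5-dien-2-yl}-7-oxabicyclo[4.1.0]heptan-2-yl 2-[bis(2,2,2-trifluoroethoxy)phosphoryl]propanoate | CC(C)=CC[C@H](OC(=O)C(C)P(=O)(OCC(F)(F)F)OCC(F)(F)F)C(=C)[C@@H]1C[C@@H]2O[C@]2(C)[C@H](OC(=O)C(C)P(=O)(OCC(F)(F)F)OCC(F)(F)F)[C@@H]1OC(C)=O
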